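The oxocene ring O1–C7–C8–C9=C10–C11–C12–C13 is read as two five-membered rings sharing the C9–C13 bond: a cyclopentane (C9 to C13) and an oxolane (O1, C7, C8, C9, C13). The precursor is therefore a cis-fused bicyclic hemiketal with tributyltin on C10, cis to C8, and the C7 benzyloxymethyl arm taken from (R)-benzyl glycidyl ether. Lead tetraacetate cuts the shared bond in one operation: C13 becomes the lactone carbonyl, tin leaves C10 and the Z-C9=C10 alkene appears exactly where the target has it, so no medium-ring cyclization is needed. The C12 bromide, the C13 ethyl group and the C1–C6 enyne acetate are then built on this lactone.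

Key step: step 4

Remark: atoms are numbered C1 (alkyne CH) to C15 (ethyl CH3) throughout; the target SMILES reads as (6R,7R,12S,13R), 3E, 9Z, and the (R)-epoxide maps directly onto (7R).
Remark: the bicyclic precursor cannot be made as a single diastereomer, because C7 is too remote to bias the stannyl addition; both cis C9/C10 diastereomers (13 and 14) are therefore carried into step 4, where C9, C10 and C13 become planar and the pair converges on one lactone.

Step 1
Reactants: 1 2-bromocyclopent-2-en-1-one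
Product: 2 6-bromo-1,4-dioxaspiro[4.4]non-6-ene
Conditions: HOCH2CH2OH, p-TsOH (cat.), benzene, reflux, Dean–Stark
Reagents that add atoms: ethane-1,2-diol, OCCO
Why: Acid-catalysed ketalization with azeotropic removal of water masks the carbonyl group, so that the C–Br bond can serve as an α-ketovinyl anion equivalent in the next step.

Step 2
Reactants: 2 6-bromo-1,4-dioxaspiro[4.4]non-6-ene; 3 (R)-benzyl glycidyl ether
Product: 6 2-[(2R)-3-(benzyloxy)-2-hydroxypropyl]cyclopent-2-en-1-one, via vinyllithium 4 (not isolated), via ketal alcohol 5 (not isolated)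
Conditions: n-BuLi, THF, −78 °C; BF3·OEt2, then 3, −78 °C; aq. oxalic acid, CH2Cl2, rt
Reagents that add atoms: water, O
Why: Bromine–lithium exchange gives the vinyllithium, which under BF3·OEt2 activation opens the terminal epoxide carbon by SN2 attack (C7 untouched, C8–C9 bond formed), and the enone ketal is hydrolysed during the mild acidic work-up.

Step 3
Reactants: 6 2-[(2R)-3-(benzyloxy)-2-hydroxypropyl]cyclopent-2-en-1-one; 7 tributyltin hydride
Product: 13 (2R,3aS,4R,6aS)-2-[(benzyloxy)methyl]-4-(tributylstannyl)hexahydro-2H-cyclopenta[b]furan-6a-ol plus 14 (2R,3aR,4S,6aR)-2-[(benzyloxy)methyl]-4-(tributylstannyl)hexahydro-2H-cyclopenta[b]furan-6a-ol, via tributylstannyllithium 8 (not isolated), via (3R) enolate alkoxide 9 (not isolated), via (3S) enolate alkoxide 10 (not isolated), via (2S,3R) hydroxy ketone 11 (not isolated), via (2R,3S) hydroxy ketone 12 (not isolated)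
Conditions: 7 (2.2 equiv), LiN(iPr)2 (2.2 equiv), THF, 0 °C; 6 added slowly at −78 °C (inverse addition); AcOH, −78 °C; crude product used directly
Reagents that add atoms: none
Why: Conjugate addition of the stannyl anion to the enone (the first equivalent only deprotonates the C7 hydroxyl) followed by kinetic protonation of the enolate on the face away from the bulky tributylstannyl group should set C9 and C10 cis, and the freed C7 hydroxyl then closes the cis-fused hemiketal by ring-chain tautomerism, which also protects C9 from epimerization.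

Step 4
Reactants: 13 (2R,3aS,4R,6aS)-2-[(benzyloxy)methyl]-4-(tributylstannyl)hexahydro-2H-cyclopenta[b]furan-6a-ol; 14 (2R,3aR,4S,6aR)-2-[(benzyloxy)methyl]-4-(tributylstannyl)hexahydro-2H-cyclopenta[b]furan-6a-ol
Product: 15 (8R,5Z)-8-[(benzyloxy)methyl]-3,4,7,8-tetrahydro-2H-oxocin-2-one
Conditions: Pb(OAc)4 (tetravalent lead), benzene, 80 °C
Reagents that add atoms: none
Why: The hemiketal oxygen replaces an acetate on tetravalent lead, and the lead alkoxide undergoes a two-electron Grob-type fragmentation in which the C9–C13 bond, held roughly antiperiplanar to the C10–Sn bond, breaks while C13=O and C9=C10 form and tin leaves as Bu3SnOAc, with lead ending as Pb(OAc)2 (divalent lead). The closest known reaction type is the lead tetraacetate fragmentation of γ-stannyl alcohols and bicyclic γ-stannyl hemiketals to unsaturated carbonyl compounds and medium-ring or macrocyclic lactones. The eight-membered ring is not closed by bond formation but unveiled by ring expansion, through cleavage of the bond shared by the two five-membered rings, so no cyclization mode applies and no cyclization entropy is paid. No stereocentre is created: C9, C10 and C13 become planar, which is why 13 and 14 give the same lactone, and C7 is untouched. The step needs cleavage of C9–C13 and not C12–C13 and a Z alkene at C9=C10; only C9–C13 is β to tin, and the cis C9/C10 relationship combined with anti elimination, reinforced by the strain of an E alkene in an eight-membered ring, fixes the Z geometry. Any trans-stannyl material should still be funnelled to 15 at 80 °C by stepwise alkoxy-radical β-scission and loss of a tributylstannyl radical.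

Step 5
Reactants: 15 (8R,5Z)-8-[(benzyloxy)methyl]-3,4,7,8-tetrahydro-2H-oxocin-2-one
Product: 17 (3R,8R,5Z)-8-[(benzyloxy)methyl]-3-hydroxy-3,4,7,8-tetrahydro-2H-oxocin-2-one, via potassium enolate 16 (not isolated)
Conditions: KN(SiMe3)2, THF, −78 °C; (±)-trans-2-(phenylsulfonyl)-3-phenyloxaziridine, −78 °C; AcOH
Reagents that add atoms: 2-(phenylsulfonyl)-3-phenyloxaziridine, O=S(=O)(c1ccccc1)N1OC1c1ccccc1
Why: Davis oxaziridine hydroxylation of the lactone enolate (C12 is the only enolizable position) should occur on the peripheral face of the folded eight-membered enolate, which with the C7 arm pseudo-equatorial places the new C12–O bond cis to that arm (12R).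

Step 6
Reactants: 17 (3R,8R,5Z)-8-[(benzyloxy)methyl]-3-hydroxy-3,4,7,8-tetrahydro-2H-oxocin-2-one
Product: 18 (3R,8R,5Z)-8-[(benzyloxy)methyl]-3-(trimethylsilyloxy)-3,4,7,8-tetrahydro-2H-oxocin-2-one
Conditions: TMSCl, Et3N, CH2Cl2, 0 °C
Reagents that add atoms: chlorotrimethylsilane, C[Si](C)(C)Cl
Why: Silylation of the secondary alcohol under mild base keeps the hydroxyl from consuming the titanium reagent in the next step and does not epimerize C12.

Step 7
Reactants: 18 (3R,8R,5Z)-8-[(benzyloxy)methyl]-3-(trimethylsilyloxy)-3,4,7,8-tetrahydro-2H-oxocin-2-one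
Product: 20 (3R,8R,5Z)-8-[(benzyloxy)methyl]-2-methylidene-3,4,7,8-tetrahydro-2H-oxocin-3-ol, via silyl-protected enol ether 19 (not isolated)
Conditions: Cp2TiMe2, toluene, 65 °C, dark; then K2CO3, MeOH, rt
Reagents that add atoms: dimethyltitanocene, C[Ti](C)(C1C=CC=C1)C1C=CC=C1
Why: Petasis methylenation converts the lactone carbonyl into the exocyclic enol ether under non-basic conditions that leave C12 and the ring alkene alone, and basic methanolysis then removes the trimethylsilyl group without the acid that would hydrolyse the enol ether.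

Step 8
Reactants: 20 (3R,8R,5Z)-8-[(benzyloxy)methyl]-2-methylidene-3,4,7,8-tetrahydro-2H-oxocin-3-ol
Product: 23 (2R,3R,8R,5Z)-8-[(benzyloxy)methyl]-2-(hydroxymethyl)-3,4,7,8-tetrahydro-2H-oxocin-3-ol, via dimethylsilyl ether 21 (not isolated), via bicyclic oxasilolane 22 (not isolated)
Conditions: (HMe2Si)2NH, rt; Pt2[(CH2=CHSiMe2)2O]3 (zerovalent platinum, cat.), toluene, rt to 50 °C; H2O2, KF, KHCO3, THF/MeOH, rt
Reagents that add atoms: hydrogen peroxide, OO
Why: Intramolecular hydrosilylation followed by Tamao–Fleming oxidation: with the C12–O bond eclipsing the enol ether, the tethered Si–H should add to the alkene face syn to H12, giving a cis-fused five-membered oxasilolane in which C14 is cis to the C12 oxygen (13S), and oxidation of the C–Si bond then reveals the primary alcohol.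

Step 9
Reactants: 23 (2R,3R,8R,5Z)-8-[(benzyloxy)methyl]-2-(hydroxymethyl)-3,4,7,8-tetrahydro-2H-oxocin-3-ol
Product: 25 [(2R,3R,8R,5Z)-8-[(benzyloxy)methyl]-3-(tert-butyldimethylsilyloxy)-3,4,7,8-tetrahydro-2H-oxocin-2-yl]methyl trifluoromethanesulfonate, via hydroxy triflate 24 (not isolated)
Conditions: Tf2O, 2,6-lutidine, CH2Cl2, −78 °C; then TBSOTf, −78 to 0 °C
Reagents that add atoms: trifluoromethanesulfonic anhydride, O=S(=O)(OS(=O)(=O)C(F)(F)F)C(F)(F)F; tert-butyldimethylsilyl trifluoromethanesulfonate, CC(C)(C)[Si](C)(C)OS(=O)(=O)C(F)(F)F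
Why: At −78 °C the primary hydroxyl is sulfonylated selectively, and silylation of the remaining secondary hydroxyl in the same flask (one-pot triflation–silylation) protects C12–O for the steps that follow.

Step 10
Reactants: 25 [(2R,3R,8R,5Z)-8-[(benzyloxy)methyl]-3-(tert-butyldimethylsilyloxy)-3,4,7,8-tetrahydro-2H-oxocin-2-yl]methyl trifluoromethanesulfonate
Product: 26 (2R,3R,8R,5Z)-8-[(benzyloxy)methyl]-3-(tert-butyldimethylsilyloxy)-2-ethyl-3,4,7,8-tetrahydro-2H-oxocin
Conditions: Me2CuLi (from MeLi, CuI), Et2O, −40 to 0 °C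
Reagents that add atoms: lithium dimethylcuprate, [Li+].C[Cu-]C
Why: SN2 displacement of the primary triflate by the Gilman cuprate forms the C14–C15 bond and completes the C13 ethyl group without touching a stereocentre.

Step 11
Reactants: 26 (2R,3R,8R,5Z)-8-[(benzyloxy)methyl]-3-(tert-butyldimethylsilyloxy)-2-ethyl-3,4,7,8-tetrahydro-2H-oxocin
Product: 27 [(2R,3R,8R,5Z)-3-(tert-butyldimethylsilyloxy)-2-ethyl-3,4,7,8-tetrahydro-2H-oxocin-8-yl]methanol
Conditions: Na, NH3 (l), THF, −78 °C; NH4Cl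
Reagents that add atoms: none
Why: Dissolving-metal cleavage removes the benzyl ether by electron transfer to the arene, while the isolated ring alkene, the dialkyl ether and the silyl ether are not reduced under these conditions.

Step 12
Reactants: 27 [(2R,3R,8R,5Z)-3-(tert-butyldimethylsilyloxy)-2-ethyl-3,4,7,8-tetrahydro-2H-oxocin-8-yl]methanol
Product: 28 (2R,3R,8R,5Z)-3-(tert-butyldimethylsilyloxy)-2-ethyl-3,4,7,8-tetrahydro-2H-oxocine-8-carbaldehyde
Conditions: Dess–Martin periodinane, CH2Cl2, 0 °C to rt; used crude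
Reagents that add atoms: none
Why: Dess–Martin oxidation gives the α-alkoxy aldehyde under near-neutral conditions, which avoids epimerization at C7.

Step 13
Reactants: 28 (2R,3R,8R,5Z)-3-(tert-butyldimethylsilyloxy)-2-ethyl-3,4,7,8-tetrahydro-2H-oxocine-8-carbaldehyde
Product: 29 (1R)-1-[(2R,3R,8R,5Z)-3-(tert-butyldimethylsilyloxy)-2-ethyl-3,4,7,8-tetrahydro-2H-oxocin-8-yl]but-3-en-1-ol
Conditions: MgBr2·OEt2, CH2=CHCH2SnBu3, CH2Cl2, −78 to −20 °C
Reagents that add atoms: allyltributylstannane, C=CC[Sn](CCCC)(CCCC)CCCC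
Why: Keck chelation-controlled allylation: magnesium bridges the aldehyde oxygen and ring oxygen O1, and the allylstannane attacks the carbonyl face on the side of H7, away from the C8 methylene, which gives the syn (6R) alcohol.

Step 14
Reactants: 29 (1R)-1-[(2R,3R,8R,5Z)-3-(tert-butyldimethylsilyloxy)-2-ethyl-3,4,7,8-tetrahydro-2H-oxocin-8-yl]but-3-en-1-ol
Product: 30 (2E,5R)-5-[(2R,3R,8R,5Z)-3-(tert-butyldimethylsilyloxy)-2-ethyl-3,4,7,8-tetrahydro-2H-oxocin-8-yl]-5-hydroxypent-2-enal
Conditions: (E)-crotonaldehyde (excess), (H2IMes)(PCy3)Cl2Ru=CHPh (second-generation Grubbs catalyst, cat.), CH2Cl2, 40 °C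
Reagents that add atoms: (E)-but-2-enal, C/C=C/C=O
Why: Cross metathesis of the terminal alkene with crotonaldehyde gives the E-enal under thermodynamic control, while the ring alkene, internal and flanked by the substituted C7 and C12 positions, should react far more slowly.

Step 15
Reactants: 30 (2E,5R)-5-[(2R,3R,8R,5Z)-3-(tert-butyldimethylsilyloxy)-2-ethyl-3,4,7,8-tetrahydro-2H-oxocin-8-yl]-5-hydroxypent-2-enal
Product: 31 (1R,3E)-1-[(2R,3R,8R,5Z)-3-(tert-butyldimethylsilyloxy)-2-ethyl-3,4,7,8-tetrahydro-2H-oxocin-8-yl]hex-3-en-5-yn-1-ol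
Conditions: TMSCHN2, LiN(iPr)2 (2.5 equiv each), THF, −78 to 0 °C; NH4Cl
Reagents that add atoms: (trimethylsilyl)diazomethane, C[Si](C)(C)C=[N+]=[N-]
Why: Colvin rearrangement: the lithiated diazo reagent adds to the aldehyde, Peterson-type loss of lithium trimethylsilanolate and then of N2 gives an alkylidene carbene, and its 1,2-hydrogen shift delivers the terminal alkyne with the E alkene intact (the extra base only deprotonates the C6 hydroxyl).

Step 16
Reactants: 31 (1R,3E)-1-[(2R,3R,8R,5Z)-3-(tert-butyldimethylsilyloxy)-2-ethyl-3,4,7,8-tetrahydro-2H-oxocin-8-yl]hex-3-en-5-yn-1-ol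
Product: 32 (1R,3E)-1-[(2R,3R,8R,5Z)-3-(tert-butyldimethylsilyloxy)-2-ethyl-3,4,7,8-tetrahydro-2H-oxocin-8-yl]hex-3-en-5-yn-1-yl acetate
Conditions: Ac2O, pyridine, DMAP (cat.), CH2Cl2, rt
Reagents that add atoms: acetic anhydride, CC(=O)OC(C)=O
Why: DMAP-catalysed acylation esterifies the only free hydroxyl (C6) with retention of configuration.

Step 17
Reactants: 32 (1R,3E)-1-[(2R,3R,8R,5Z)-3-(tert-butyldimethylsilyloxy)-2-ethyl-3,4,7,8-tetrahydro-2H-oxocin-8-yl]hex-3-en-5-yn-1-yl acetate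
Product: 33 (1R,3E)-1-[(2R,3R,8R,5Z)-2-ethyl-3-hydroxy-3,4,7,8-tetrahydro-2H-oxocin-8-yl]hex-3-en-5-yn-1-yl acetate
Conditions: HF·pyridine, pyridine, THF, 0 °C to rt
Reagents that add atoms: none
Why: Buffered fluoride cleaves the Si–O bond at C12 while the acetate, which cannot migrate to the distant C12 oxygen, and the terminal enyne are inert.

Step 18
Reactants: 33 (1R,3E)-1-[(2R,3R,8R,5Z)-2-ethyl-3-hydroxy-3,4,7,8-tetrahydro-2H-oxocin-8-yl]hex-3-en-5-yn-1-yl acetate
Product: 34 (1R,3E)-1-[(2R,3S,8R,5Z)-3-bromo-2-ethyl-3,4,7,8-tetrahydro-2H-oxocin-8-yl]hex-3-en-5-yn-1-yl acetate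
Conditions: CBr4, (n-C8H17)3P, toluene, 70 °C
Reagents that add atoms: carbon tetrabromide, BrC(Br)(Br)Br
Why: Appel-type bromination: the C12 hydroxyl is activated as an alkoxyphosphonium ion and displaced by bromide in an SN2 step with inversion, turning the all-cis (12R) alcohol into the (12S) bromide trans to the ethyl group.

Compound list
1 | 2-bromocyclopent-2-en-1-one | O=C1CCC=C1Br | starting material
2 | 6-bromo-1,4-dioxaspiro[4.4]non-6-ene | BrC1=CCCC12OCCO2 | intermediate
3 | (R)-benzyl glycidyl ether | c1ccccc1COC[C@H]1CO1 | starting material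
4 | (1,4-dioxaspiro[4.4]non-6-en-6-yl)lithium (not isolated) | [Li]C1=CCCC12OCCO2 | intermediate
5 | (2R)-1-(benzyloxy)-3-(1,4-dioxaspiro[4.4]non-6-en-6-yl)propan-2-ol (not isolated) | O[C@H](CC1=CCCC12OCCO2)COCc1ccccc1 | intermediate
6 | 2-[(2R)-3-(benzyloxy)-2-hydroxypropyl]cyclopent-2-en-1-one | O=C1CCC=C1C[C@@H](O)COCc1ccccc1 | intermediate
7 | tributyltin hydride | CCCC[SnH](CCCC)CCCC | starting material
8 | tributylstannyllithium (not isolated) | [Li][Sn](CCCC)(CCCC)CCCC | intermediate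
9 | lithium (3R)-2-[(2R)-3-(benzyloxy)-2-(lithiooxy)propyl]-3-(tributylstannyl)cyclopent-1-en-1-olate (not isolated) | [Li]OC1=C(C[C@@H](O[Li])COCc2ccccc2)[C@@H](CC1)[Sn](CCCC)(CCCC)CCCC | intermediate
10 | lithium (3S)-2-[(2R)-3-(benzyloxy)-2-(lithiooxy)propyl]-3-(tributylstannyl)cyclopent-1-en-1-olate (not isolated) | [Li]OC1=C(C[C@@H](O[Li])COCc2ccccc2)[C@H](CC1)[Sn](CCCC)(CCCC)CCCC | intermediate
11 | (2S,3R)-2-[(2R)-3-(benzyloxy)-2-hydroxypropyl]-3-(tributylstannyl)cyclopentan-1-one, open form of 13 (not isolated) | O=C1CC[C@@H]([Sn](CCCC)(CCCC)CCCC)[C@H]1C[C@@H](O)COCc1ccccc1 | intermediate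
12 | (2R,3S)-2-[(2R)-3-(benzyloxy)-2-hydroxypropyl]-3-(tributylstannyl)cyclopentan-1-one, open form of 14 (not isolated) | O=C1CC[C@H]([Sn](CCCC)(CCCC)CCCC)[C@@H]1C[C@@H](O)COCc1ccccc1 | intermediate
13 | (2R,3aS,4R,6aS)-2-[(benzyloxy)methyl]-4-(tributylstannyl)hexahydro-2H-cyclopenta[b]furan-6a-ol | O[C@]12CC[C@@H]([Sn](CCCC)(CCCC)CCCC)[C@H]1C[C@H](COCc3ccccc3)O2 | intermediate
14 | (2R,3aR,4S,6aR)-2-[(benzyloxy)methyl]-4-(tributylstannyl)hexahydro-2H-cyclopenta[b]furan-6a-ol | O[C@@]12CC[C@H]([Sn](CCCC)(CCCC)CCCC)[C@@H]1C[C@H](COCc3ccccc3)O2 | intermediate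
15 | (8R,5Z)-8-[(benzyloxy)methyl]-3,4,7,8-tetrahydro-2H-oxocin-2-one | c1ccccc1COC[C@H]1C/C=C\CCC(=O)O1 | intermediate
16 | potassium enolate of 15 (not isolated) | c1ccccc1COC[C@H]1C/C=C\CC=C(O[K])O1 | intermediate
17 | (3R,8R,5Z)-8-[(benzyloxy)methyl]-3-hydroxy-3,4,7,8-tetrahydro-2H-oxocin-2-one | c1ccccc1COC[C@H]1C/C=C\C[C@@H](O)C(=O)O1 | intermediate
18 | (3R,8R,5Z)-8-[(benzyloxy)methyl]-3-(trimethylsilyloxy)-3,4,7,8-tetrahydro-2H-oxocin-2-one | c1ccccc1COC[C@H]1C/C=C\C[C@@H](O[Si](C)(C)C)C(=O)O1 | intermediate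
19 | (3R,8R,5Z)-8-[(benzyloxy)methyl]-2-methylidene-3-(trimethylsilyloxy)-3,4,7,8-tetrahydro-2H-oxocin (not isolated) | c1ccccc1COC[C@H]1C/C=C\C[C@@H](O[Si](C)(C)C)C(=C)O1 | intermediate
20 | (3R,8R,5Z)-8-[(benzyloxy)methyl]-2-methylidene-3,4,7,8-tetrahydro-2H-oxocin-3-ol | c1ccccc1COC[C@H]1C/C=C\C[C@@H](O)C(=C)O1 | intermediate
21 | (3R,8R,5Z)-8-[(benzyloxy)methyl]-3-(dimethylsilyloxy)-2-methylidene-3,4,7,8-tetrahydro-2H-oxocin (not isolated) | c1ccccc1COC[C@H]1C/C=C\C[C@@H](O[SiH](C)C)C(=C)O1 | intermediate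
22 | cis-fused 2,2-dimethyl-1-oxa-2-silacyclopentane bridging C12–O and C14 of the (7R,12R,13S)-oxocene (not isolated) | c1ccccc1COC[C@H]1C/C=C\C[C@H]2O[Si](C)(C)C[C@H]2O1 | intermediate
23 | (2R,3R,8R,5Z)-8-[(benzyloxy)methyl]-2-(hydroxymethyl)-3,4,7,8-tetrahydro-2H-oxocin-3-ol | c1ccccc1COC[C@H]1C/C=C\C[C@@H](O)[C@@H](CO)O1 | intermediate
24 | [(2R,3R,8R,5Z)-8-[(benzyloxy)methyl]-3-hydroxy-3,4,7,8-tetrahydro-2H-oxocin-2-yl]methyl trifluoromethanesulfonate (not isolated) | c1ccccc1COC[C@H]1C/C=C\C[C@@H](O)[C@@H](COS(=O)(=O)C(F)(F)F)O1 | intermediate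
25 | [(2R,3R,8R,5Z)-8-[(benzyloxy)methyl]-3-(tert-butyldimethylsilyloxy)-3,4,7,8-tetrahydro-2H-oxocin-2-yl]methyl trifluoromethanesulfonate | c1ccccc1COC[C@H]1C/C=C\C[C@@H](O[Si](C)(C)C(C)(C)C)[C@@H](COS(=O)(=O)C(F)(F)F)O1 | intermediate
26 | (2R,3R,8R,5Z)-8-[(benzyloxy)methyl]-3-(tert-butyldimethylsilyloxy)-2-ethyl-3,4,7,8-tetrahydro-2H-oxocin | c1ccccc1COC[C@H]1C/C=C\C[C@@H](O[Si](C)(C)C(C)(C)C)[C@@H](CC)O1 | intermediate
27 | [(2R,3R,8R,5Z)-3-(tert-butyldimethylsilyloxy)-2-ethyl-3,4,7,8-tetrahydro-2H-oxocin-8-yl]methanol | OC[C@H]1C/C=C\C[C@@H](O[Si](C)(C)C(C)(C)C)[C@@H](CC)O1 | intermediate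
28 | (2R,3R,8R,5Z)-3-(tert-butyldimethylsilyloxy)-2-ethyl-3,4,7,8-tetrahydro-2H-oxocine-8-carbaldehyde | O=C[C@H]1C/C=C\C[C@@H](O[Si](C)(C)C(C)(C)C)[C@@H](CC)O1 | intermediate
29 | (1R)-1-[(2R,3R,8R,5Z)-3-(tert-butyldimethylsilyloxy)-2-ethyl-3,4,7,8-tetrahydro-2H-oxocin-8-yl]but-3-en-1-ol | C=CC[C@@H](O)[C@H]1C/C=C\C[C@@H](O[Si](C)(C)C(C)(C)C)[C@@H](CC)O1 | intermediate
30 | (2E,5R)-5-[(2R,3R,8R,5Z)-3-(tert-butyldimethylsilyloxy)-2-ethyl-3,4,7,8-tetrahydro-2H-oxocin-8-yl]-5-hydroxypent-2-enal | O=C/C=C/C[C@@H](O)[C@H]1C/C=C\C[C@@H](O[Si](C)(C)C(C)(C)C)[C@@H](CC)O1 | intermediate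
31 | (1R,3E)-1-[(2R,3R,8R,5Z)-3-(tert-butyldimethylsilyloxy)-2-ethyl-3,4,7,8-tetrahydro-2H-oxocin-8-yl]hex-3-en-5-yn-1-ol | C#C/C=C/C[C@@H](O)[C@H]1C/C=C\C[C@@H](O[Si](C)(C)C(C)(C)C)[C@@H](CC)O1 | intermediate
32 | (1R,3E)-1-[(2R,3R,8R,5Z)-3-(tert-butyldimethylsilyloxy)-2-ethyl-3,4,7,8-tetrahydro-2H-oxocin-8-yl]hex-3-en-5-yn-1-yl acetate | C#C/C=C/C[C@@H](OC(C)=O)[C@H]1C/C=C\C[C@@H](O[Si](C)(C)C(C)(C)C)[C@@H](CC)O1 | intermediate
33 | (1R,3E)-1-[(2R,3R,8R,5Z)-2-ethyl-3-hydroxy-3,4,7,8-tetrahydro-2H-oxocin-8-yl]hex-3-en-5-yn-1-yl acetate | C#C/C=C/C[C@@H](OC(C)=O)[C@H]1C/C=C\C[C@@H](O)[C@@H](CC)O1 | intermediate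
34 | (1R,3E)-1-[(2R,3S,8R,5Z)-3-bromo-2-ethyl-3,4,7,8-tetrahydro-2H-oxocin-8-yl]hex-3-en-5-yn-1-yl acetate | C#C/C=C/C[C@@H](OC(C)=O)[C@H]1C/C=C\C[C@H](Br)[C@@H](CC)O1 | target

Total step count: 18.
Longest linear sequence: 18 steps (1 to 34); 3 and 7 enter as single building blocks.

Steps most likely to fail

Step 4. The lead alkoxide may form poorly from a hemiketal that equilibrates with its open hydroxy ketone, acetic acid may cause protodestannylation, or partial epimerization at C9 before the step may remove the anti alignment so that unselective β-scission competes. The fallback gives up the fragmentation and closes the ring by lactonization; it sets out from 3 and returns at 15. Pent-4-ynoic acid is doubly deprotonated (n-BuLi, THF/DMPU) and its acetylide opens 3 at the terminal carbon to give (7R)-8-(benzyloxy)-7-hydroxyoct-4-ynoic acid F1. Semihydrogenation (H2, Pd/CaCO3 poisoned by Pb(OAc)2, quinoline) gives (4Z,7R)-8-(benzyloxy)-7-hydroxyoct-4-enoic acid F2. Yamaguchi lactonization (2,4,6-trichlorobenzoyl chloride, Et3N, then DMAP, toluene, high dilution), helped by the Z alkene, should then give 15.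

Step 5. Facial selectivity in the enolate oxidation may be poor or reversed, which would place the C12 oxygen trans to the C7 arm and then misdirect C13 in step 8. The fallback corrects C12 by inversion and no longer relies on enolate face selection; it sets out from 15 and returns at 17. The same oxidation is run and the trans alcohol (3S,8R,5Z)-8-[(benzyloxy)methyl]-3-hydroxy-3,4,7,8-tetrahydro-2H-oxocin-2-one F3 is collected. A Mitsunobu reaction with chloroacetic acid (PPh3, DIAD, THF) inverts C12 to give (3R,8R,5Z)-8-[(benzyloxy)methyl]-2-oxo-3,4,7,8-tetrahydro-2H-oxocin-3-yl chloroacetate F4, and thiourea with NaHCO3 in ethanol removes the chloroacetyl group to give 17.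

Step 8. The tethered silane may add to the ring alkene at C10 and not to the enol ether, or hydrogen may be delivered to the wrong face of C13. The fallback replaces the tethered delivery by an intermolecular hydroboration; it sets out from 20 and returns at 25. Silylation (TBSCl, imidazole, DMF) gives (3R,8R,5Z)-8-[(benzyloxy)methyl]-3-(tert-butyldimethylsilyloxy)-2-methylidene-3,4,7,8-tetrahydro-2H-oxocin F5. Hydroboration with 9-BBN, which strongly prefers the 1,1-disubstituted enol ether over the internal ring alkene and should deliver hydrogen to C13 on the face away from the C12 silyl ether, followed by NaOH/H2O2, gives [(2R,3R,8R,5Z)-8-[(benzyloxy)methyl]-3-(tert-butyldimethylsilyloxy)-3,4,7,8-tetrahydro-2H-oxocin-2-yl]methanol F6. Triflation (Tf2O, 2,6-lutidine, −78 °C) then gives 25.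

Further compounds
F1 | step 4 | (7R)-8-(benzyloxy)-7-hydroxyoct-4-ynoic acid | OC(=O)CCC#CC[C@@H](O)COCc1ccccc1
F2 | step 4 | (4Z,7R)-8-(benzyloxy)-7-hydroxyoct-4-enoic acid | OC(=O)CC/C=C\C[C@@H](O)COCc1ccccc1
F3 | step 5 | (3S,8R,5Z)-8-[(benzyloxy)methyl]-3-hydroxy-3,4,7,8-tetrahydro-2H-oxocin-2-one | c1ccccc1COC[C@H]1C/C=C\C[C@H](O)C(=O)O1
F4 | step 5 | (3R,8R,5Z)-8-[(benzyloxy)methyl]-2-oxo-3,4,7,8-tetrahydro-2H-oxocin-3-yl chloroacetate | c1ccccc1COC[C@H]1C/C=C\C[C@@H](OC(=O)CCl)C(=O)O1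
F5 | step 8 | (3R,8R,5Z)-8-[(benzyloxy)methyl]-3-(tert-butyldimethylsilyloxy)-2-methylidene-3,4,7,8-tetrahydro-2H-oxocin | c1ccccc1COC[C@H]1C/C=C\C[C@@H](O[Si](C)(C)C(C)(C)C)C(=C)O1
F6 | step 8 | [(2R,3R,8R,5Z)-8-[(benzyloxy)methyl]-3-(tert-butyldimethylsilyloxy)-3,4,7,8-tetrahydro-2H-oxocin-2-yl]methanol | c1ccccc1COC[C@H]1C/C=C\C[C@@H](O[Si](C)(C)C(C)(C)C)[C@@H](CO)O1
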